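**Retrosynthetic overview**
- The target is traced back to its bis(dimethyl ketal), and this to two acids, hexadecanoic acid and 11-(2,3,5-trimethoxy-6-methylphenyl)undecanoic acid. One anodic operation in one cell joins them: the arene is first raised to the quinone bisketal, then a mixed Kolbe coupling makes the C10′–C11′ bond of the side chain.
- Enabling feature: this bond lies between two CH2 groups of an unbranched chain, ten carbons from ring carbon C6, so both partners are primary, unstabilised radicals from unbranched carboxylates. The para C1/C4 oxygens with the C2 methoxy let the ring travel as a 1,2,4-trimethoxybenzene, which the same anode turns into a bisketal that should be silent at the Kolbe potential.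
- The aryl acid comes from saponification and reductive O-methylation of a quinone ester. That ester comes from Ag/persulfate decarboxylative radical alkylation of 2-methoxy-5-methyl-1,4-benzoquinone at C6 with monomethyl dodecanedioate.
- Rings: the only ring is bought as the quinone. No ring is formed; it only changes oxidation level (quinone → arene → bisketal → quinone).

Key step: step 4

Assumption: 2-methoxy-5-methyl-1,4-benzoquinone and monomethyl dodecanedioate are treated as catalogue chemicals, and the side chain is read as unbranched C25 (pentacosyl).

Step 1
Reactants: 1 2-methoxy-5-methyl-1,4-benzoquinone; 2 12-methoxy-12-oxododecanoic acid (monomethyl dodecanedioate)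
Product: 3 methyl 11-(5-methoxy-2-methyl-3,6-dioxocyclohexa-1,4-dien-1-yl)undecanoate
Conditions: AgNO3 (0.3 equiv), (NH4)2S2O8 (1.5 equiv), MeCN/H2O 1:1, 70 °C
Reagents that add atoms: none
Why: Ag(I)/persulfate oxidative decarboxylation of 2 gives a nucleophilic primary alkyl radical that should add to C6 of 1, the only unsubstituted carbon of the electron-poor C5=C6 alkene, rather than to C3 of the methoxy-bearing vinylogous-ester alkene, and the adduct is re-oxidised to the quinone (Jacobsen–Torssell radical alkylation of quinones).

Step 2
Reactants: 3 methyl 11-(5-methoxy-2-methyl-3,6-dioxocyclohexa-1,4-dien-1-yl)undecanoate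
Product: 5 methyl 11-(2,3,5-trimethoxy-6-methylphenyl)undecanoate, via hydroquinone ester 4 (not isolated)
Conditions: Na2S2O4, THF/H2O, rt; then Me2SO4, K2CO3, acetone, reflux, Ar
Reagents that add atoms: dimethyl sulfate, COS(=O)(=O)OC
Why: Dithionite reduces the quinone to the hydroquinone, and both phenols are then O-methylated (Williamson ether synthesis) while the methyl ester is untouched.

Step 3
Reactants: 5 methyl 11-(2,3,5-trimethoxy-6-methylphenyl)undecanoate
Product: 6 11-(2,3,5-trimethoxy-6-methylphenyl)undecanoic acid
Conditions: LiOH·H2O, THF/MeOH/H2O, rt; then 1 M HCl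
Reagents that add atoms: lithium hydroxide (hydroxide oxygen), [Li+].[OH-]
Why: Ester saponification; aryl methyl ethers are inert to hydroxide.

Step 4
Reactants: 6 11-(2,3,5-trimethoxy-6-methylphenyl)undecanoic acid; 7 hexadecanoic acid (palmitic acid)
Product: 9 3,3,4,6,6-pentamethoxy-1-methyl-2-pentacosylcyclohexa-1,4-diene, via bisketal carboxylate 8 (not isolated)
Conditions: NaOMe (2 equiv), MeOH, Pt anode/Pt cathode, undivided cell, 0 °C, ca. 15 mA/cm2 until 6 is consumed; then 7 (8 equiv), hexane upper layer, 45 °C, ca. 250 mA/cm2; NaHCO3 work-up
Reagents that add atoms: methanol, CO (delivered as sodium methoxide, [Na+].[O-]C)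
Why: Proposed new method: in basic methanol at low current density the trimethoxyarene of 6 is the most easily oxidised group and should undergo two-electron anodic oxidation with methoxide capture at the two para-related C–OMe carbons to give the quinone bis(dimethyl ketal) carboxylate 8, the closest known reaction type being the anodic bisketalisation of 1,4-dimethoxyarenes in KOH/MeOH; addition of 7 then turns the bath into a partially neutralised mixed-acid solution in which, at high current density on smooth platinum, both carboxylates are discharged to acyloxy radicals that lose CO2 and the two primary alkyl radicals combine at the anode, the closest known reaction type being the mixed Kolbe electrolysis of unbranched fatty acids. The combination of the two anodic events in one cell on one substrate, and a Kolbe coupling in the presence of a quinone bisketal, are the untested parts. No ring is closed and no stereocentre is formed. The step needs cross- over homo-coupling, secured statistically by the excess of cheap 7 (its homodimer is a hydrocarbon that chromatography removes), and radical coupling over two-electron Hofer–Moest oxidation, secured by the absence of any α-substituent in either acid. It also needs the ring to survive the Kolbe potential, which the order of events should secure: after the first stage no arene is left, both ring alkenes are flanked by two electron-withdrawing ketal carbons, and the carboxylate layer on platinum should keep neutral organics from the anode.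

Step 5
Reactants: 9 3,3,4,6,6-pentamethoxy-1-methyl-2-pentacosylcyclohexa-1,4-diene
Product: 10 2-methoxy-5-methyl-6-pentacosyl-1,4-benzoquinone
Conditions: 1 M HCl aq, THF, rt
Reagents that add atoms: water, O
Why: Acid-catalysed hydrolysis of both dimethyl ketals through oxocarbenium ions should release the two quinone carbonyls, while the C2 methoxy group, now part of a vinylogous ester, is stable to dilute aqueous acid at room temperature.

**Compound list**
1 | 2-methoxy-5-methyl-1,4-benzoquinone | COC1=CC(=O)C(C)=CC1=O | starting material
2 | 12-methoxy-12-oxododecanoic acid (monomethyl dodecanedioate) | COC(=O)CCCCCCCCCCC(=O)O | starting material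
3 | methyl 11-(5-methoxy-2-methyl-3,6-dioxocyclohexa-1,4-dien-1-yl)undecanoate | COC(=O)CCCCCCCCCCC1=C(C)C(=O)C=C(OC)C1=O | intermediate
4 | methyl 11-(2,5-dihydroxy-3-methoxy-6-methylphenyl)undecanoate | COC(=O)CCCCCCCCCCc1c(C)c(O)cc(OC)c1O | intermediate
5 | methyl 11-(2,3,5-trimethoxy-6-methylphenyl)undecanoate | COC(=O)CCCCCCCCCCc1c(C)c(OC)cc(OC)c1OC | intermediate
6 | 11-(2,3,5-trimethoxy-6-methylphenyl)undecanoic acid | OC(=O)CCCCCCCCCCc1c(C)c(OC)cc(OC)c1OC | intermediate
7 | hexadecanoic acid (palmitic acid) | CCCCCCCCCCCCCCCC(=O)O | starting material
8 | sodium 11-(3,3,5,6,6-pentamethoxy-2-methylcyclohexa-1,4-dien-1-yl)undecanoate | [Na+].[O-]C(=O)CCCCCCCCCCC1=C(C)C(OC)(OC)C=C(OC)C1(OC)OC | intermediate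
9 | 3,3,4,6,6-pentamethoxy-1-methyl-2-pentacosylcyclohexa-1,4-diene | CCCCCCCCCCCCCCCCCCCCCCCCCC1=C(C)C(OC)(OC)C=C(OC)C1(OC)OC | intermediate
10 | 2-methoxy-5-methyl-6-pentacosyl-1,4-benzoquinone (5-methoxy-2-methyl-3-pentacosylcyclohexa-2,5-diene-1,4-dione) | CCCCCCCCCCCCCCCCCCCCCCCCCC1=C(C)C(=O)C=C(OC)C1=O | target

**Step count**
Total steps: 5. Longest linear sequence: 5 steps (1 → 3 → 5 → 6 → 9 → 10); 7 enters at step 4.

**Steps most likely to fail**

Step 4 (Proposed new method). What may go wrong: anodic over-oxidation of the bisketal diene at the Kolbe potential, passivation of the platinum anode by the waxy products so that the second stage stalls, or dominant homo-coupling. The fallback uses known chemistry, sets out from 6 and comes back at 10. Acid 6 is esterified with N-hydroxyphthalimide (DIC, DMAP, CH2Cl2) to the redox-active ester 1,3-dioxoisoindolin-2-yl 11-(2,3,5-trimethoxy-6-methylphenyl)undecanoate F1. Commercial 1-bromopentadecane is converted with Mg in THF to pentadecylmagnesium bromide F2 and, with ZnCl2, to dipentadecylzinc F3. Nickel-catalysed decarboxylative Negishi alkyl–alkyl coupling of F1 with F3 (NiCl2·glyme, 4,4′-di-tert-butyl-2,2′-bipyridine, THF/DMF, rt) should form the same CH2–CH2 bond and give 1,2,5-trimethoxy-4-methyl-3-pentacosylbenzene F4. Oxidative demethylation of F4 with ceric ammonium nitrate (MeCN/H2O, 0 °C) across the para-dimethoxy pair should then give 10.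

Step 1. What may go wrong: oxidative degradation of the quinone by Ag(II)/sulfate radicals, low conversion of the acid, and some radical addition at C3. The fallback sets out from 1 and comes back at 4. Hydroboration of commercial methyl undec-10-enoate with BH3·THF (one third equivalent, 0 °C) gives tris(11-methoxy-11-oxoundecyl)borane F5. Its oxidant-free reductive 1,4-alkylation of quinone 1 (THF, trace of air as initiator, rt, aqueous work-up) should deliver hydroquinone ester 4 directly. The product is at the hydroquinone level and cannot be alkylated or oxidised further; 4 is then methylated as in step 2.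

Step 5. What may go wrong: stalling at the monoketal stage, because the second ketal sits next to the methoxy-bearing carbon and is deactivated, and, on forcing, hydrolytic loss of the C2 methoxy group. The fallback sets out from 9 and comes back at 10. Exhaustive hydrolysis of 9 (3 M HCl, dioxane, 60 °C) is driven deliberately to the vinylogous acid 2-hydroxy-5-methyl-6-pentacosyl-1,4-benzoquinone F6. O-methylation of F6 with trimethylsilyldiazomethane (MeOH/toluene, 0 °C) should give 10.

**Further compounds**
F1 | step 4 | 1,3-dioxoisoindolin-2-yl 11-(2,3,5-trimethoxy-6-methylphenyl)undecanoate | O=C(CCCCCCCCCCc1c(C)c(OC)cc(OC)c1OC)ON1C(=O)c2ccccc2C1=O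
F2 | step 4 | pentadecylmagnesium bromide | CCCCCCCCCCCCCCC[Mg]Br
F3 | step 4 | dipentadecylzinc | CCCCCCCCCCCCCCC[Zn]CCCCCCCCCCCCCCC
F4 | step 4 | 1,2,5-trimethoxy-4-methyl-3-pentacosylbenzene | CCCCCCCCCCCCCCCCCCCCCCCCCc1c(C)c(OC)cc(OC)c1OC
F5 | step 1 | tris(11-methoxy-11-oxoundecyl)borane | COC(=O)CCCCCCCCCCB(CCCCCCCCCCC(=O)OC)CCCCCCCCCCC(=O)OC
F6 | step 5 | 2-hydroxy-5-methyl-6-pentacosyl-1,4-benzoquinone | CCCCCCCCCCCCCCCCCCCCCCCCCC1=C(C)C(=O)C=C(O)C1=O
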